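**Retrosynthetic overview**

1. Target 18 ⇐ 17 by removal of the MOM group on O7.
2. 17 ⇐ 16. The C4 carbonyl sits on C4a, ortho to the O1 ether of ring A, and C2–C3 with the C2 aryl group is a 1-arylvinyl group on O1. Adding the formyl C–H of 16 across this enol ether (H to C2, acyl carbon to C3) closes ring C and sets the C2–H stereocentre in one catalytic asymmetric step.
3. 16 ⇐ aryl ester 13 by carbonyl methylenation, with the formyl carbon carried as CH2OTBS; 13 ⇐ phenol 10 + chromene acid 12.
4. 10 ⇐ resorcinol 1 by two directed metalations (prenyl between the oxygens, then formyl) and chelation-directed release of the 2-hydroxyl; 12 ⇐ purchased chromene nitrile 11.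
5. Ring order: ring A and the chromene bicycle are bought in; ring C is the only ring made, and it is made last.

Key step: step 12

Assumption: the sense of induction of the new hydroacylation cannot be assigned in advance for this substrate class; the DTBM-SEGPHOS antipode that delivers the 2S product is the one meant.

**Route**

Step 1
Reactants: 1 resorcinol
Product: 2 1,3-bis(methoxymethoxy)benzene
Conditions: NaH (2.4 equiv), MOMCl (2.3 equiv), DMF, 0 °C → rt
Reagents that add atoms: chloromethyl methyl ether, COCCl
Why: Double Williamson-type O-alkylation of the bis-phenoxide with the reactive α-chloro ether is the standard MOM protection and should go cleanly on oxygen in DMF.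

Step 2
Reactants: 2 1,3-bis(methoxymethoxy)benzene; 3 prenyl bromide (1-bromo-3-methylbut-2-ene)
Product: 5 1,3-bis(methoxymethoxy)-2-(3-methylbut-2-en-1-yl)benzene, via 2-lithio-1,3-bis(methoxymethoxy)benzene 4 (not isolated)
Conditions: n-BuLi, THF, 0 °C → rt; then CuBr·SMe2 (10 mol %), 3, –78 °C → rt
Reagents that add atoms: none
Why: Directed ortho-metalation, in which both OMOM groups steer the base to the C–H between them, followed by copper-assisted SN2 alkylation of the aryl anion at the unhindered primary carbon of the allylic bromide, which should give the linear prenyl group.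

Step 3
Reactants: 5 1,3-bis(methoxymethoxy)-2-(3-methylbut-2-en-1-yl)benzene
Product: 7 2,4-bis(methoxymethoxy)-3-(3-methylbut-2-en-1-yl)benzaldehyde, via 4-lithio-1,3-bis(methoxymethoxy)-2-(3-methylbut-2-en-1-yl)benzene 6 (not isolated)
Conditions: n-BuLi, TMEDA, THF, –20 → 0 °C; then DMF, –78 °C → rt; H2O
Reagents that add atoms: N,N-dimethylformamide, CN(C)C=O
Why: Second directed ortho-metalation, in which the ring C–H next to an OMOM group is expected to be removed faster than the benzylic allylic CH2, followed by formylation of the aryllithium with DMF.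

Step 4
Reactants: 7 2,4-bis(methoxymethoxy)-3-(3-methylbut-2-en-1-yl)benzaldehyde
Product: 8 2-hydroxy-4-(methoxymethoxy)-3-(3-methylbut-2-en-1-yl)benzaldehyde
Conditions: MgBr2·OEt2 (2 equiv), toluene/Et2O, 0 °C → rt; aqueous work-up
Reagents that add atoms: none
Why: Chelation-controlled ether cleavage, in which magnesium held between the formyl oxygen and O2 activates only the neighbouring acetal for opening by bromide, while the para MOM group cannot chelate and the mild Lewis acid should leave the prenyl alkene alone.

Step 5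
Reactants: 8 2-hydroxy-4-(methoxymethoxy)-3-(3-methylbut-2-en-1-yl)benzaldehyde
Product: 9 2-(hydroxymethyl)-5-(methoxymethoxy)-6-(3-methylbut-2-en-1-yl)phenol
Conditions: NaBH4, MeOH/THF, 0 °C
Reagents that add atoms: none
Why: Borohydride 1,2-reduction of the aldehyde; nothing else in 8 is reducible under these conditions, and the product is used at once to limit quinone methide formation.

Step 6
Reactants: 9 2-(hydroxymethyl)-5-(methoxymethoxy)-6-(3-methylbut-2-en-1-yl)phenol
Product: 10 2-{[(tert-butyldimethylsilyl)oxy]methyl}-5-(methoxymethoxy)-6-(3-methylbut-2-en-1-yl)phenol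
Conditions: TBSCl (1.05 equiv), imidazole, CH2Cl2, 0 °C
Reagents that add atoms: tert-butyldimethylsilyl chloride, CC(C)(C)[Si](C)(C)Cl
Why: Chemoselective silylation, in which the unhindered primary benzylic hydroxyl should react faster than the phenol flanked by two ortho substituents, so that one equivalent masks only the future formyl carbon.

Step 7
Reactants: 11 2,2-dimethyl-2H-chromene-6-carbonitrile
Product: 12 2,2-dimethyl-2H-chromene-6-carboxylic acid
Conditions: NaOH, EtOH/H2O, reflux; then aqueous HCl to pH 3
Reagents that add atoms: sodium hydroxide, [Na+].[OH-]; water, O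
Why: Base hydrolysis of an aryl nitrile through the primary amide to the carboxylate; the chromene ring and its styrenic alkene are inert to hydroxide.

Step 8
Reactants: 10 2-{[(tert-butyldimethylsilyl)oxy]methyl}-5-(methoxymethoxy)-6-(3-methylbut-2-en-1-yl)phenol; 12 2,2-dimethyl-2H-chromene-6-carboxylic acid
Product: 13 2-{[(tert-butyldimethylsilyl)oxy]methyl}-5-(methoxymethoxy)-6-(3-methylbut-2-en-1-yl)phenyl 2,2-dimethyl-2H-chromene-6-carboxylate
Conditions: DCC (1.3 equiv), DMAP (0.5 equiv), CH2Cl2, 0 °C → rt
Reagents that add atoms: none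
Why: Steglich esterification, in which the O-acylisourea passes the acyl group through the N-acylpyridinium ion to the hindered phenol under neutral conditions that spare the silyl ether, the acetal and both alkenes.

Step 9
Reactants: 13 2-{[(tert-butyldimethylsilyl)oxy]methyl}-5-(methoxymethoxy)-6-(3-methylbut-2-en-1-yl)phenyl 2,2-dimethyl-2H-chromene-6-carboxylate
Product: 14 tert-butyl{[2-{[1-(2,2-dimethyl-2H-chromen-6-yl)ethenyl]oxy}-4-(methoxymethoxy)-3-(3-methylbut-2-en-1-yl)phenyl]methoxy}dimethylsilane
Conditions: Cp2TiMe2 (3 equiv), toluene, 70 °C, dark; filtration through basic alumina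
Reagents that add atoms: dimethyltitanocene, [CH3-].[CH3-].[Ti+4].c1cc[cH-]c1.c1cc[cH-]c1
Why: Petasis methylenation, in which thermally formed Cp2Ti=CH2 adds [2+2] to the ester carbonyl and cycloreverts to the enol ether and titanocene oxide; aryl benzoates are established substrates, and the non-acidic reagent should leave the acetal, the silyl ether and the more substituted alkenes alone while the formyl carbon stays masked.

Step 10
Reactants: 14 tert-butyl{[2-{[1-(2,2-dimethyl-2H-chromen-6-yl)ethenyl]oxy}-4-(methoxymethoxy)-3-(3-methylbut-2-en-1-yl)phenyl]methoxy}dimethylsilane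
Product: 15 {2-{[1-(2,2-dimethyl-2H-chromen-6-yl)ethenyl]oxy}-4-(methoxymethoxy)-3-(3-methylbut-2-en-1-yl)phenyl}methanol
Conditions: TBAF, THF, 0 °C; pH 7 buffer; Et3N-deactivated silica
Reagents that add atoms: none
Why: Fluoride-induced cleavage of the Si–O bond; the basic, buffered medium should keep the acid-labile enol ether intact and prevent addition of the new hydroxyl across it.

Step 11
Reactants: 15 {2-{[1-(2,2-dimethyl-2H-chromen-6-yl)ethenyl]oxy}-4-(methoxymethoxy)-3-(3-methylbut-2-en-1-yl)phenyl}methanol
Product: 16 2-{[1-(2,2-dimethyl-2H-chromen-6-yl)ethenyl]oxy}-4-(methoxymethoxy)-3-(3-methylbut-2-en-1-yl)benzaldehyde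
Conditions: activated MnO2 (excess), CH2Cl2, rt
Reagents that add atoms: none
Why: Heterogeneous MnO2 oxidation is selective for benzylic alcohols and neutral, so the enol ether, the acetal and the alkenes should survive and over-oxidation is not expected.

Step 12
Reactants: 16 2-{[1-(2,2-dimethyl-2H-chromen-6-yl)ethenyl]oxy}-4-(methoxymethoxy)-3-(3-methylbut-2-en-1-yl)benzaldehyde
Product: 17 (2S)-2-(2,2-dimethyl-2H-chromen-6-yl)-7-(methoxymethoxy)-8-(3-methylbut-2-en-1-yl)-2,3-dihydro-4H-chromen-4-one
Conditions: [Rh(cod)Cl]2 (2.5 mol %), DTBM-SEGPHOS (5.5 mol %, whichever enantiomer leads to the 2S product), NaB[3,5-(CF3)2C6H3]4 (6 mol %), 1,4-dioxane, 60 °C, argon, rigorously dry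
Reagents that add atoms: none
Why: Proposed new method: the cationic bisphosphine complex of monovalent rhodium should insert into the formyl C–H bond of 16, bind the tethered 1-arylvinyl ether, pass hydride to its oxygen- and aryl-bearing carbon (the future C2) to give a seven-membered acyl alkyl rhodacycle of trivalent rhodium with the metal on the CH2 terminus, and reductively eliminate to form C3–C4. The closest known reaction type is the rhodium-catalysed enantioselective endo hydroacylation of ortho-allyl- and ortho-vinylbenzaldehydes carrying 1,1-disubstituted alkenes, which gives 3-substituted tetralones and indanones; here the tether atom is an ether oxygen and the alkene is an enol ether. Ring C closes in the 6-endo-trig mode, because the opposite insertion would put rhodium on a fully substituted carbon and would have to form the quaternary centre of a 2-aryl-2-methylbenzofuran-3-one by reductive elimination. The C2 stereocentre is set by the chiral bisphosphine, which selects the alkene face that receives the hydride; since insertion may be reversible, this selection may be expressed only at the reductive elimination. The step needs endo over exo closure, insertion faster than decarbonylation, and no reaction at the other alkenes: the 1,1-disubstitution secures the first, the short tether through O1 that holds the alkene beside the acyl rhodium hydride should help the second, and the prenyl and chromene double bonds are more substituted and cannot reach the formyl group. Dry, acid-free conditions are needed so that the cationic metal neither hydrolyses the enol ether nor drives it onto the formyl group.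

Step 13
Reactants: 17 (2S)-2-(2,2-dimethyl-2H-chromen-6-yl)-7-(methoxymethoxy)-8-(3-methylbut-2-en-1-yl)-2,3-dihydro-4H-chromen-4-one
Product: 18 (2S)-2-(2,2-dimethyl-2H-chromen-6-yl)-7-hydroxy-8-(3-methylbut-2-en-1-yl)-2,3-dihydro-4H-chromen-4-one
Conditions: 2 M HCl, MeOH/THF, rt → 40 °C
Reagents that add atoms: none
Why: Acid-catalysed acetal cleavage (transacetalisation to methanol) frees the C7 phenol; C2 should keep its configuration because ring opening to the chalcone is a base-driven process, and dilute acid at this temperature should not cyclise the prenyl group or add to the chromene.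

**Compound list**

1 | resorcinol | Oc1cccc(O)c1 | starting material
2 | 1,3-bis(methoxymethoxy)benzene | COCOc1cccc(OCOC)c1 | intermediate
3 | prenyl bromide (1-bromo-3-methylbut-2-ene) | CC(C)=CCBr | starting material
4 | 2-lithio-1,3-bis(methoxymethoxy)benzene | [Li]c1c(OCOC)cccc1OCOC | intermediate
5 | 1,3-bis(methoxymethoxy)-2-(3-methylbut-2-en-1-yl)benzene | COCOc1cccc(OCOC)c1CC=C(C)C | intermediate
6 | 4-lithio-1,3-bis(methoxymethoxy)-2-(3-methylbut-2-en-1-yl)benzene | [Li]c1ccc(OCOC)c(CC=C(C)C)c1OCOC | intermediate
7 | 2,4-bis(methoxymethoxy)-3-(3-methylbut-2-en-1-yl)benzaldehyde | O=Cc1ccc(OCOC)c(CC=C(C)C)c1OCOC | intermediate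
8 | 2-hydroxy-4-(methoxymethoxy)-3-(3-methylbut-2-en-1-yl)benzaldehyde | O=Cc1ccc(OCOC)c(CC=C(C)C)c1O | intermediate
9 | 2-(hydroxymethyl)-5-(methoxymethoxy)-6-(3-methylbut-2-en-1-yl)phenol | OCc1ccc(OCOC)c(CC=C(C)C)c1O | intermediate
10 | 2-{[(tert-butyldimethylsilyl)oxy]methyl}-5-(methoxymethoxy)-6-(3-methylbut-2-en-1-yl)phenol | CC(C)(C)[Si](C)(C)OCc1ccc(OCOC)c(CC=C(C)C)c1O | intermediate
11 | 2,2-dimethyl-2H-chromene-6-carbonitrile | CC1(C)C=Cc2cc(C#N)ccc2O1 | starting material
12 | 2,2-dimethyl-2H-chromene-6-carboxylic acid | CC1(C)C=Cc2cc(C(=O)O)ccc2O1 | intermediate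
13 | 2-{[(tert-butyldimethylsilyl)oxy]methyl}-5-(methoxymethoxy)-6-(3-methylbut-2-en-1-yl)phenyl 2,2-dimethyl-2H-chromene-6-carboxylate | CC(C)(C)[Si](C)(C)OCc1ccc(OCOC)c(CC=C(C)C)c1OC(=O)c1ccc2c(c1)C=CC(C)(C)O2 | intermediate
14 | tert-butyl{[2-{[1-(2,2-dimethyl-2H-chromen-6-yl)ethenyl]oxy}-4-(methoxymethoxy)-3-(3-methylbut-2-en-1-yl)phenyl]methoxy}dimethylsilane | CC(C)(C)[Si](C)(C)OCc1ccc(OCOC)c(CC=C(C)C)c1OC(=C)c1ccc2c(c1)C=CC(C)(C)O2 | intermediate
15 | {2-{[1-(2,2-dimethyl-2H-chromen-6-yl)ethenyl]oxy}-4-(methoxymethoxy)-3-(3-methylbut-2-en-1-yl)phenyl}methanol | OCc1ccc(OCOC)c(CC=C(C)C)c1OC(=C)c1ccc2c(c1)C=CC(C)(C)O2 | intermediate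
16 | 2-{[1-(2,2-dimethyl-2H-chromen-6-yl)ethenyl]oxy}-4-(methoxymethoxy)-3-(3-methylbut-2-en-1-yl)benzaldehyde | C=C(Oc1c(C=O)ccc(OCOC)c1CC=C(C)C)c1ccc2c(c1)C=CC(C)(C)O2 | intermediate
17 | (2S)-2-(2,2-dimethyl-2H-chromen-6-yl)-7-(methoxymethoxy)-8-(3-methylbut-2-en-1-yl)-2,3-dihydro-4H-chromen-4-one | CC(C)=CCc1c(OCOC)ccc2c1O[C@H](c1ccc3c(c1)C=CC(C)(C)O3)CC2=O | intermediate
18 | (2S)-2-(2,2-dimethyl-2H-chromen-6-yl)-7-hydroxy-8-(3-methylbut-2-en-1-yl)-2,3-dihydro-4H-chromen-4-one | CC(C)=CCc1c(O)ccc2c1O[C@H](c1ccc3c(c1)C=CC(C)(C)O3)CC2=O | target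

**Step count and risks**

Total step count: 13. Longest linear sequence: 12 (steps 1–6 and 8–13; step 7 is the side branch).

Steps most likely to fail:

1. Step 12 (new method). The acyl rhodium hydride may lose CO before it inserts. The hydride may go to the CH2 terminus, followed by exo closure to the benzofuranone. The cationic metal may drive the enol ether onto the formyl group or hydrolyse it. Facial selection may be weak. The fallback uses known chemistry, sets out from 8 and 11, and comes back at 17. Addition of MeMgBr (excess, THF, 0 °C) to 8 gives 2-(1-hydroxyethyl)-5-(methoxymethoxy)-6-(3-methylbut-2-en-1-yl)phenol F1. MnO2 oxidises this to 1-[2-hydroxy-4-(methoxymethoxy)-3-(3-methylbut-2-en-1-yl)phenyl]ethan-1-one F2. Reduction of 11 with i-Bu2AlH (toluene, –78 °C, then aqueous acid) gives 2,2-dimethyl-2H-chromene-6-carbaldehyde F3. Claisen–Schmidt condensation of F2 with F3 (KOH, EtOH, rt) gives (E)-3-(2,2-dimethyl-2H-chromen-6-yl)-1-[2-hydroxy-4-(methoxymethoxy)-3-(3-methylbut-2-en-1-yl)phenyl]prop-2-en-1-one F4. NaOAc in refluxing EtOH closes ring C by oxa-Michael addition to racemic 2-(2,2-dimethyl-2H-chromen-6-yl)-7-(methoxymethoxy)-8-(3-methylbut-2-en-1-yl)chroman-4-one F5. Preparative HPLC on a chiral stationary phase then separates the 2S enantiomer 17.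

2. Step 9. Addition of the titanium methylidene to the doubly ortho-substituted ester may be slow. The oxatitanacycle may break up by loss of the aryloxide instead of titanocene oxide. The enol ether may hydrolyse during isolation. The fallback sets out from 10 and comes back at 14. Iridium-catalysed transvinylation of 10 with vinyl acetate ([Ir(cod)Cl]2, Na2CO3, toluene, 100 °C) gives tert-butyl{[2-(ethenyloxy)-4-(methoxymethoxy)-3-(3-methylbut-2-en-1-yl)phenyl]methoxy}dimethylsilane F6. A Heck arylation under the cationic manifold (Pd(OAc)2, dppp, Et3N, AgOTf, DMF, 80 °C) with purchased 6-bromo-2,2-dimethyl-2H-chromene F7 should place the aryl group on the oxygen-bearing alkene carbon and give 14.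

3. Step 4. Site selectivity may be lost with cleavage of both acetals, or the Lewis acid may induce addition of the freed phenol to the prenyl alkene. The fallback sets out from 7 and comes back at 8. Both MOM groups are removed (2 M HCl, MeOH/THF, rt) to give 2,4-dihydroxy-3-(3-methylbut-2-en-1-yl)benzaldehyde F8. MOMCl (1.05 equiv) with K2CO3 in acetone should then alkylate only the 4-hydroxyl, because the 2-hydroxyl is held in a hydrogen bond to the formyl group, and give 8.

**Further compounds**

F1 | step 12 | 2-(1-hydroxyethyl)-5-(methoxymethoxy)-6-(3-methylbut-2-en-1-yl)phenol | CC(O)c1ccc(OCOC)c(CC=C(C)C)c1O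
F2 | step 12 | 1-[2-hydroxy-4-(methoxymethoxy)-3-(3-methylbut-2-en-1-yl)phenyl]ethan-1-one | CC(=O)c1ccc(OCOC)c(CC=C(C)C)c1O
F3 | step 12 | 2,2-dimethyl-2H-chromene-6-carbaldehyde | CC1(C)C=Cc2cc(C=O)ccc2O1
F4 | step 12 | (E)-3-(2,2-dimethyl-2H-chromen-6-yl)-1-[2-hydroxy-4-(methoxymethoxy)-3-(3-methylbut-2-en-1-yl)phenyl]prop-2-en-1-one | COCOc1ccc(C(=O)/C=C/c2ccc3c(c2)C=CC(C)(C)O3)c(O)c1CC=C(C)C
F5 | step 12 | racemic 2-(2,2-dimethyl-2H-chromen-6-yl)-7-(methoxymethoxy)-8-(3-methylbut-2-en-1-yl)chroman-4-one | CC(C)=CCc1c(OCOC)ccc2c1OC(c1ccc3c(c1)C=CC(C)(C)O3)CC2=O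
F6 | step 9 | tert-butyl{[2-(ethenyloxy)-4-(methoxymethoxy)-3-(3-methylbut-2-en-1-yl)phenyl]methoxy}dimethylsilane | CC(C)(C)[Si](C)(C)OCc1ccc(OCOC)c(CC=C(C)C)c1OC=C
F7 | step 9 | 6-bromo-2,2-dimethyl-2H-chromene (purchased) | CC1(C)C=Cc2cc(Br)ccc2O1
F8 | step 4 | 2,4-dihydroxy-3-(3-methylbut-2-en-1-yl)benzaldehyde | CC(C)=CCc1c(O)ccc(C=O)c1O
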